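With the lactone numbered O1, C2 (chain), C3 (carboxyl C7), C4 (exocyclic methylene C6) and C5 (carbonyl), everything rests on the C3–C4 bond. It joins the stereogenic C3 to an sp2 carbon carrying a one-carbon exocyclic alkene, the imprint of a radical adding to an alkyne. Trivalent titanium opens a terminal epoxide homolytically to the C3 radical (C7 stays as CH2O), which closes the O1–C5 ring by 5-exo-dig attack on an O-propargyl group and sets C3 trans to the C2 chain. The precursor is the (R)-configured propargyl ether of a terminal epoxy alcohol whose chain ends in a dioxolane-masked methyl ketone; the oxirane configuration is erased and therefore immaterial.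

Key step: step 8

Remark on the chemistry: in step 11 acid cleavage of the silyl ether and of the dioxolane is assumed to precede the chromium oxidation, so the keto alcohol and the keto aldehyde are listed as intermediates that are not isolated.

Step 1
Reactants: 1 ω-pentadecalactone
Product: 2 15-hydroxy-N-methoxy-N-methylpentadecanamide
Conditions: MeNH(OMe)·HCl (1.5 equiv), iPrMgCl (3.0 equiv), THF, −20 °C → 0 °C
Reagents that add atoms: N,O-dimethylhydroxylamine hydrochloride, CNOC.Cl
Why: Weinreb aminolysis of a lactone, in which the magnesium amide made from the amine salt and iPrMgCl attacks the lactone carbonyl faster than iPrMgCl itself and the resulting N-methoxy-N-methylamide does not react further at this temperature.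

Step 2
Reactants: 2 15-hydroxy-N-methoxy-N-methylpentadecanamide; 3 methylmagnesium bromide
Product: 4 16-hydroxyhexadecan-2-one
Conditions: MeMgBr (3 equiv), THF, 0 °C; aq. NH4Cl
Reagents that add atoms: methylmagnesium bromide, C[Mg]Br
Why: Weinreb ketone synthesis, in which one equivalent of MeMgBr deprotonates the hydroxyl and a second adds once to the amide, the magnesium chelate holding the tetrahedral adduct until work-up so that no tertiary alcohol should form.

Step 3
Reactants: 4 16-hydroxyhexadecan-2-one
Product: 5 14-(2-methyl-1,3-dioxolan-2-yl)tetradecan-1-ol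
Conditions: ethylene glycol (5 equiv), pTsOH·H2O (cat.), toluene, reflux, Dean–Stark trap
Reagents that add atoms: ethylene glycol, OCCO
Why: Acid-catalysed ketalisation driven by azeotropic removal of water masks the ketone as a dioxolane that tolerates the Grignard, hydride-base, radical and non-acidic chromium steps that follow.

Step 4
Reactants: 5 14-(2-methyl-1,3-dioxolan-2-yl)tetradecan-1-ol
Product: 6 14-(2-methyl-1,3-dioxolan-2-yl)tetradecanal
Conditions: (COCl)2, DMSO, CH2Cl2, −78 °C; Et3N, −78 °C → 0 °C
Reagents that add atoms: none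
Why: Swern oxidation takes the primary alcohol to the aldehyde under anhydrous, non-acidic conditions that spare the dioxolane and cannot over-oxidise.

Step 5
Reactants: 6 14-(2-methyl-1,3-dioxolan-2-yl)tetradecanal; 7 vinylmagnesium bromide
Product: 8 rac-16-(2-methyl-1,3-dioxolan-2-yl)hexadec-1-en-3-ol
Conditions: vinylMgBr (1.3 equiv), THF, −78 °C → 0 °C; aq. NH4Cl
Reagents that add atoms: vinylmagnesium bromide, C=C[Mg]Br
Why: Grignard 1,2-addition to the aldehyde gives the secondary allylic alcohol as the racemate, the carbinol centre being left uncontrolled here because it is resolved in the next step.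

Step 6
Reactants: 8 rac-16-(2-methyl-1,3-dioxolan-2-yl)hexadec-1-en-3-ol
Product: 9 (1R)-14-(2-methyl-1,3-dioxolan-2-yl)-1-[(2S)-oxiran-2-yl]tetradecan-1-ol (erythro epoxy alcohol)
Conditions: Ti(OiPr)4 (0.1 equiv), D-(−)-diisopropyl tartrate (0.15 equiv), tBuOOH (0.45 equiv), 4 Å molecular sieves, CH2Cl2, −20 °C
Reagents that add atoms: tert-butyl hydroperoxide, CC(C)(C)OO
Why: Sharpless kinetic-resolution epoxidation, in which the titanium–D-tartrate catalyst should epoxidise the (R)-alcohol much faster than its antipode and deliver oxygen to the alkene face that gives the erythro product, so the carbinol centre (C2 of the target) is selected as R and the oxirane centre is set as S by the tartrate, the unreacted S half of 8 being removed by chromatography.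

Step 7
Reactants: 9 (1R)-14-(2-methyl-1,3-dioxolan-2-yl)-1-[(2S)-oxiran-2-yl]tetradecan-1-ol; 10 propargyl bromide
Product: 11 2-methyl-2-[(14R)-14-[(2S)-oxiran-2-yl]-14-(prop-2-yn-1-yloxy)tetradecyl]-1,3-dioxolane
Conditions: NaH (1.2 equiv), propargyl bromide (1.5 equiv), Bu4NI (cat.), THF, 0 °C → rt
Reagents that add atoms: propargyl bromide, C#CCBr
Why: Williamson etherification of the sodium alkoxide with a very reactive propargylic bromide at low temperature in an aprotic solvent, where O-alkylation should outrun Payne-type epoxide migration, and no stereocentre is touched.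

Step 8
Reactants: 11 2-methyl-2-[(14R)-14-[(2S)-oxiran-2-yl]-14-(prop-2-yn-1-yloxy)tetradecyl]-1,3-dioxolane
Product: 12 [(2R,3R)-2-[13-(2-methyl-1,3-dioxolan-2-yl)tridecyl]-4-methylideneoxolan-3-yl]methanol (2,3-trans)
Conditions: Cp2TiCl2 (2.5 equiv), Zn dust, THF, rt, the green Cp2TiCl solution added slowly to 11; sat. aq. NH4Cl
Reagents that add atoms: none
Why: Cp2TiCl (trivalent titanium, formed from Cp2TiCl2 and Zn) gives one electron to the oxirane, whose C–O bond breaks towards the more substituted carbon to leave a secondary radical at C3 with C7 held as a titanium alkoxide; this radical adds to the near alkyne carbon C4, and the vinyl radical is quenched by hydrogen abstraction from THF or by a second Cp2TiCl and protonation on work-up. The closest known reaction type is the Nugent–RajanBabu reductive epoxide opening coupled to radical cyclisation, which is established for epoxy propargyl ethers. The one ring formed, the oxolane O1–C2–C3–C4–C5, closes in the 5-exo-dig mode and leaves C6 as the exocyclic methylene. The one new stereocentre, C3, is controlled by the existing C2 centre: in a chair-like Beckwith–Houk transition state the long C2 chain sits pseudo-equatorial and the bulky titanoxymethyl group on the planar radical carbon turns away from it, which should give the 2,3-trans product, while the oxirane centre is destroyed and plays no part. The step needs regioselective homolysis (secured by the preference for the secondary radical), ring closure faster than capture of the radical by a second titanium (secured by the fast 5-exo-dig closure and the slow addition of the reagent) and chemoselectivity (secured by the inertness of the dioxolane and of the terminal alkyne C–H towards Cp2TiCl).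

Step 9
Reactants: 12 [(2R,3R)-2-[13-(2-methyl-1,3-dioxolan-2-yl)tridecyl]-4-methylideneoxolan-3-yl]methanol
Product: 13 tert-butyl-dimethyl-{[(2R,3R)-2-[13-(2-methyl-1,3-dioxolan-2-yl)tridecyl]-4-methylideneoxolan-3-yl]methoxy}silane
Conditions: TBSCl, imidazole, CH2Cl2, rt
Reagents that add atoms: tert-butyldimethylsilyl chloride, CC(C)(C)[Si](C)(C)Cl
Why: Imidazole-promoted silylation of the primary alcohol shields C7–OH from the chromium reagent of the next step without touching the alkene, the dioxolane or either stereocentre.

Step 10
Reactants: 13 tert-butyl-dimethyl-{[(2R,3R)-2-[13-(2-methyl-1,3-dioxolan-2-yl)tridecyl]-4-methylideneoxolan-3-yl]methoxy}silane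
Product: 14 (4R,5R)-4-{[tert-butyl(dimethyl)silyl]oxymethyl}-3-methylidene-5-[13-(2-methyl-1,3-dioxolan-2-yl)tridecyl]oxolan-2-one
Conditions: CrO3 (20 equiv), pyridine (40 equiv), CH2Cl2, rt
Reagents that add atoms: chromium trioxide, O=[Cr](=O)=O
Why: Allylic oxidation with the Collins reagent (CrO3·2py) should convert the C5 methylene, which is both allylic and next to the ring oxygen and hence the most easily oxidised C–H site, into the lactone carbonyl under non-acidic conditions that keep the silyl ether and the dioxolane.

Step 11
Reactants: 14 (4R,5R)-4-{[tert-butyl(dimethyl)silyl]oxymethyl}-3-methylidene-5-[13-(2-methyl-1,3-dioxolan-2-yl)tridecyl]oxolan-2-one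
Product: 17 (2R,3S)-4-methylidene-5-oxo-2-(14-oxopentadecyl)oxolane-3-carboxylic acid (target), via keto alcohol 15 (not isolated), via keto aldehyde 16 (not isolated)
Conditions: Jones reagent (CrO3, H2SO4, H2O), acetone, 0 °C → rt; iPrOH quench
Reagents that add atoms: water, O
Why: Jones oxidation, in which the aqueous sulfuric acid cleaves the primary silyl ether and the dioxolane and chromic acid oxidises the freed primary alcohol through the aldehyde hydrate to the acid, the acidic medium avoiding base-induced migration of the exocyclic alkene or epimerisation at C3.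

Compound list
1 | ω-pentadecalactone (oxacyclohexadecan-2-one) | O=C1CCCCCCCCCCCCCCO1 | starting material
2 | 15-hydroxy-N-methoxy-N-methylpentadecanamide | CON(C)C(=O)CCCCCCCCCCCCCCO | intermediate
3 | methylmagnesium bromide | C[Mg]Br | starting material
4 | 16-hydroxyhexadecan-2-one | CC(=O)CCCCCCCCCCCCCCO | intermediate
5 | 14-(2-methyl-1,3-dioxolan-2-yl)tetradecan-1-ol | OCCCCCCCCCCCCCCC1(C)OCCO1 | intermediate
6 | 14-(2-methyl-1,3-dioxolan-2-yl)tetradecanal | O=CCCCCCCCCCCCCCC1(C)OCCO1 | intermediate
7 | vinylmagnesium bromide | C=C[Mg]Br | starting material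
8 | rac-16-(2-methyl-1,3-dioxolan-2-yl)hexadec-1-en-3-ol | C=CC(O)CCCCCCCCCCCCCC1(C)OCCO1 | intermediate
9 | (1R)-14-(2-methyl-1,3-dioxolan-2-yl)-1-[(2S)-oxiran-2-yl]tetradecan-1-ol | O[C@H](CCCCCCCCCCCCCC2(C)OCCO2)[C@@H]1CO1 | intermediate
10 | propargyl bromide (3-bromoprop-1-yne) | C#CCBr | starting material
11 | 2-methyl-2-[(14R)-14-[(2S)-oxiran-2-yl]-14-(prop-2-yn-1-yloxy)tetradecyl]-1,3-dioxolane | C#CCO[C@H](CCCCCCCCCCCCCC2(C)OCCO2)[C@@H]1CO1 | intermediate
12 | [(2R,3R)-2-[13-(2-methyl-1,3-dioxolan-2-yl)tridecyl]-4-methylideneoxolan-3-yl]methanol | C=C1CO[C@H](CCCCCCCCCCCCCC2(C)OCCO2)[C@H]1CO | intermediate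
13 | tert-butyl-dimethyl-{[(2R,3R)-2-[13-(2-methyl-1,3-dioxolan-2-yl)tridecyl]-4-methylideneoxolan-3-yl]methoxy}silane | C=C1CO[C@H](CCCCCCCCCCCCCC2(C)OCCO2)[C@H]1CO[Si](C)(C)C(C)(C)C | intermediate
14 | (4R,5R)-4-{[tert-butyl(dimethyl)silyl]oxymethyl}-3-methylidene-5-[13-(2-methyl-1,3-dioxolan-2-yl)tridecyl]oxolan-2-one | C=C1C(=O)O[C@H](CCCCCCCCCCCCCC2(C)OCCO2)[C@H]1CO[Si](C)(C)C(C)(C)C | intermediate
15 | (4R,5R)-4-(hydroxymethyl)-3-methylidene-5-(14-oxopentadecyl)oxolan-2-one | C=C1C(=O)O[C@H](CCCCCCCCCCCCCC(C)=O)[C@H]1CO | intermediate
16 | (2R,3S)-4-methylidene-5-oxo-2-(14-oxopentadecyl)oxolane-3-carbaldehyde | C=C1C(=O)O[C@H](CCCCCCCCCCCCCC(C)=O)[C@H]1C=O | intermediate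
17 | (2R,3S)-4-methylidene-5-oxo-2-(14-oxopentadecyl)oxolane-3-carboxylic acid | C=C1C(=O)O[C@H](CCCCCCCCCCCCCC(C)=O)[C@H]1C(=O)O | target

Total step count: 11
Longest linear sequence: 11 steps (1 → 17)

Steps most likely to fail

Step 8. The β-titanoxy radical may be captured by a second Cp2TiCl before it cyclises, after which the alkyltitanium eliminates to the alkene (net deoxygenation), or the radical may be reduced without ring closure. Discrimination between the two faces of the planar C3 radical may also be weaker than planned. The fallback keeps the C3–C4 bond but makes the radical without titanium, by known tin chemistry, and sets out from 11. Hydrolytic opening of the oxirane at C7 with water and a catalytic amount of (S,S)-N,N′-bis(3,5-di-tert-butylsalicylidene)cyclohexane-1,2-diaminocobalt acetate (trivalent cobalt, the antipode expected to be matched) in THF should give (2S,3R)-16-(2-methyl-1,3-dioxolan-2-yl)-3-(prop-2-yn-1-yloxy)hexadecane-1,2-diol F1. Silylation of the primary hydroxyl (TBSCl, imidazole, 0 °C) should give (2S,3R)-1-(tert-butyldimethylsilyloxy)-16-(2-methyl-1,3-dioxolan-2-yl)-3-(prop-2-yn-1-yloxy)hexadecan-2-ol F2. 1,1′-Thiocarbonyldiimidazole should then convert the secondary hydroxyl into the O-alkyl imidazole-1-carbothioate F3. Bu3SnH and AIBN in hot benzene at high dilution (Barton–McCombie radical generation) should produce the same C3 radical, now carrying CH2OTBS, which closes 5-exo-dig and comes back to the route at 13.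

Step 10. Hydrogen abstraction may occur at the tertiary allylic C3–H instead of C5, the exocyclic double bond may migrate, or the oxidation may stall in spite of the large excess of reagent. The fallback replaces the direct chromium oxidation by a two-stage passage through the lactol and sets out from 13. Catalytic SeO2 with tBuOOH in CH2Cl2 (ene reaction followed by a [2,3]-sigmatropic shift, the path by which allyl ethers are oxidised at the oxygen-bearing carbon) should give (4R,5R)-4-{[tert-butyl(dimethyl)silyl]oxymethyl}-3-methylidene-5-[13-(2-methyl-1,3-dioxolan-2-yl)tridecyl]oxolan-2-ol F4 as an anomer mixture. Ag2CO3 on Celite in refluxing benzene (Fetizon oxidation) should then oxidise the lactol and come back to the route at 14.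

Step 6. The rate difference between the antipodes of 8 may be too small, or the terminal epoxy alcohol may be opened on the titanium centre, so that 9 is obtained with insufficient enantiomeric purity. The same weakness would show in step 7 as base-induced epoxide migration. The fallback runs the resolution in the opposite sense and installs the oxirane last, setting out from 8. Epoxidation with L-(+)-diisopropyl tartrate, Ti(OiPr)4 and tBuOOH, taken past half conversion, should consume the S antipode as (1S)-14-(2-methyl-1,3-dioxolan-2-yl)-1-[(2R)-oxiran-2-yl]tetradecan-1-ol F5, which is discarded. It should leave (3R)-16-(2-methyl-1,3-dioxolan-2-yl)hexadec-1-en-3-ol F6, whose enantiomeric purity rises with conversion. NaH and propargyl bromide should give 2-methyl-2-[(14R)-14-(prop-2-yn-1-yloxy)hexadec-15-en-1-yl]-1,3-dioxolane F7, on which no epoxide migration is possible. Buffered mCPBA (NaHCO3, CH2Cl2), which attacks the alkene in preference to the alkyne, should give 11 together with its oxirane epimer 2-methyl-2-[(14R)-14-[(2R)-oxiran-2-yl]-14-(prop-2-yn-1-yloxy)tetradecyl]-1,3-dioxolane F8. Because the oxirane centre is erased in step 8, the mixture comes back to the route at 11 and converges on 12.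

Further compounds
F1 | step 8 | (2S,3R)-16-(2-methyl-1,3-dioxolan-2-yl)-3-(prop-2-yn-1-yloxy)hexadecane-1,2-diol | C#CCO[C@H](CCCCCCCCCCCCCC1(C)OCCO1)[C@@H](O)CO
F2 | step 8 | (2S,3R)-1-(tert-butyldimethylsilyloxy)-16-(2-methyl-1,3-dioxolan-2-yl)-3-(prop-2-yn-1-yloxy)hexadecan-2-ol | C#CCO[C@H](CCCCCCCCCCCCCC1(C)OCCO1)[C@@H](O)CO[Si](C)(C)C(C)(C)C
F3 | step 8 | O-[(2S,3R)-1-(tert-butyldimethylsilyloxy)-16-(2-methyl-1,3-dioxolan-2-yl)-3-(prop-2-yn-1-yloxy)hexadecan-2-yl] 1H-imidazole-1-carbothioate | C#CCO[C@H](CCCCCCCCCCCCCC1(C)OCCO1)[C@@H](OC(=S)n1ccnc1)CO[Si](C)(C)C(C)(C)C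
F4 | step 10 | (4R,5R)-4-{[tert-butyl(dimethyl)silyl]oxymethyl}-3-methylidene-5-[13-(2-methyl-1,3-dioxolan-2-yl)tridecyl]oxolan-2-ol (anomer mixture) | C=C1C(O)O[C@H](CCCCCCCCCCCCCC2(C)OCCO2)[C@H]1CO[Si](C)(C)C(C)(C)C
F5 | step 6 | (1S)-14-(2-methyl-1,3-dioxolan-2-yl)-1-[(2R)-oxiran-2-yl]tetradecan-1-ol | O[C@@H](CCCCCCCCCCCCCC2(C)OCCO2)[C@H]1CO1
F6 | step 6 | (3R)-16-(2-methyl-1,3-dioxolan-2-yl)hexadec-1-en-3-ol | C=C[C@H](O)CCCCCCCCCCCCCC1(C)OCCO1
F7 | step 6 | 2-methyl-2-[(14R)-14-(prop-2-yn-1-yloxy)hexadec-15-en-1-yl]-1,3-dioxolane | C#CCO[C@H](CCCCCCCCCCCCCC1(C)OCCO1)C=C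
F8 | step 6 | 2-methyl-2-[(14R)-14-[(2R)-oxiran-2-yl]-14-(prop-2-yn-1-yloxy)tetradecyl]-1,3-dioxolane | C#CCO[C@H](CCCCCCCCCCCCCC2(C)OCCO2)[C@H]1CO1
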